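## Analysis of the target

The target (28) is a sesquineolignan built on a 2,5-diaryl-3,4-dimethyltetrahydrofuran (O1, C2–C5). The C2 aryl group (ring B, 3-methoxy-4-alkoxyphenyl) is linked through its 4-oxygen to C8'' of a 1-arylpropan-1-ol side chain (C7'' carbinol on ring A, C9'' methyl); ring A and ring C (on C5) are 4-hydroxy-3-methoxyphenyl groups. There are six stereocentres: (2R,3R,4R,5S) in the ring, meaning C2-aryl/C3-methyl trans, C3-methyl/C4-methyl trans and C4-methyl/C5-aryl cis (the two aryls cis), and (7''R,8''R) in the side chain, a threo aryloxy alcohol. The side-chain centres are too far from the ring to be relayed from it and need their own source of chirality. The sensitive sites are the two free phenols, the para-hydroxybenzylic alcohol at C7'' and the benzylic ethers at C2 and C5; all of the benzylic C–O bonds ionise under acid and would epimerise, so the end of the route has to be non-acidic and non-oxidising. The difficulties are the four contiguous ring stereocentres with one cis relationship (C4/C5) that is not the thermodynamic one, the distinction of three nearly identical guaiacyl rings, and the distinction of two secondary benzylic alcohols (C5–OH before ring closure and C7''–OH). The strategy rests on C2: it is bonded to O1 and to ring B, the only ring that still carries two ether oxygens once the phenols of rings A and C are acylated, so C2 can travel as a CH2 group and be made the electrophile late, by oxidation, when the C5 hydroxyl closes the ring.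

## Retrosynthetic reasoning

**28 to 27 to 26 (unmasking).** The last two operations only remove protecting groups: the Si–O bond at C7'' of 27, then the two aryl acetates of 26. Acid-labile groups are excluded because C2, C5 and C7'' are all benzylic and oxygenated, so the groups are chosen to fall to fluoride and to mild base.

**26 to 24 through cation 25 (O1–C2).** The ring is opened at O1–C2 and not at O1–C5, because only C2 sits on the dialkoxy ring B; ring C in 24 is an acetoxyarene and neither ionises nor is oxidised, so the C5 oxygen keeps its configuration and acts as the nucleophile. The gain is that 24 is an acyclic 1,4-diaryl-2,3-dimethylbutan-1-ol whose three stereocentres can be set by acyclic methods, and that C2 is a plain CH2 that can be attached by cross-coupling. The forward reaction has to abstract hydride at C2 only, close faster than the cation eliminates, place the aryl trans to the C3 methyl and stop before the product ether is oxidised again. An all-acetate precursor would be simplest to unmask, but an acetate at C7'' cannot be present when an aryl Grignard reagent creates C5–OH, and the two secondary benzylic alcohols cannot be told apart afterwards. 24 therefore carries a silyl ether at C7'' and acetates only on the phenols. The C7'' oxygen must be capped in any case, since a free hydroxyl there could add to the ipso carbon of cation 25 and let the aryl ether migrate.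

**24 to 23 to 22 (phenol protecting-group exchange).** The aryl silyl ethers needed for the organometallic steps are exchanged for acetates after the last such step. Aryl silyl ethers can be cleaved beside an alkyl silyl ether, and phenols can be acetylated beside a secondary alcohol, so C5–OH stays free without a protection step of its own.

**22 to 21 and 14 (C5–aryl).** Cutting the C5–ring C bond leaves the α-methyl aldehyde 21 and the aryl Grignard reagent 14. The addition must follow the Felkin–Anh sense, which is the one that becomes C4/C5 cis in the ring.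

**21 to 19 via 20 (aldehyde from an alkene).** The aldehyde is masked as an (E)-propenyl group, which survives the cross-coupling and is cleaved through diol 20 without touching the electron-rich arenes.

**19 to 8 and 17 via 18 (C2–ring B).** The bond between C2 and ring B is cut to a primary alkyl iodide 8 and aryl bromide 17; the alkylzinc reagent 18 couples under palladium catalysis. This is the convergent step, and it makes no stereochemical demand because C2 is still CH2.

**8 to 7 to 6 to 3 (via 4 and 5), from 1 and 2 (C3–C4).** The two methyl-bearing centres come from one [3,3] shift of ester 3: the C3–C4 bond forms, the carbinol chirality is transferred and the syn relationship follows from the ketene acetal geometry of 4. Ester 3 is obtained enantioenriched from racemic 1 by lipase acylation with 2, which installs the propanoate at the same time. Acid 6 is reduced to 7 and converted to iodide 8.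

**17 to 16 to 15, from 12 and 14; 12 to 11, from 9 and 10; 14 from 13 from 10.** C8'' is taken from the chiral pool: 9 is etherified with phenol 10 with inversion to 11, which is converted to Weinreb amide 12. Grignard reagent 14 is made once from silyl ether 13 and serves twice: with 12 it gives ketone 15, and later it supplies ring C. Catalyst-controlled reduction of 15 sets C7'' (16), and silylation gives 17. Phenol 10 supplies all three aromatic rings.

## Alternatives that were turned down

**Alternative 1:** The two C–CH3 bonds at C3 and C4 are disconnected on a preformed lactone. In the forward step, butenolide A1 (C2 aryl with the protected side chain) takes up a methyl cuprate at C3 anti to the aryl, and the enolate is methylated at C4 anti to the new methyl, giving all-trans lactone A2 in one flask.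
- For: three contiguous centres follow from one by substrate control, with no enolate-geometry question. On control of C3 and C4 this is stronger than the chosen route. C5 would follow by aryllithium addition to the carbonyl of A2 and ionic silane reduction, with hydride entering anti to the C4 methyl, which fits the 4,5-cis target.
- Against: the key step closes no ring and leaves the C5 aryl still to be attached. The Lewis acid needed for that reduction acts on a molecule that already holds the ionisable C2 benzylic ether on ring B and the benzylic SEM ether at C7''. Enantioenriched A1 needs its own asymmetric step on a substrate carrying the whole side chain. The benzyl ether must be removed by hydrogenolysis next to two benzylic ring C–O bonds, and the SEM group needs a further step.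
- Comparison: the chosen strategy offers instead a convergent coupling with no stereochemical demand, no Lewis acid on the finished ring, and protecting groups removed by base and fluoride only.

**Alternative 2:** O1–C5 and C2–C3 are disconnected together. In the forward step, trans-2-aryl-3-methylcyclopropane-1,1-diester A3 and side-chain aldehyde A4 combine under Sn(OTf)2: the aldehyde oxygen opens the cyclopropane at the aryl-bearing carbon with inversion and the malonate closes onto the carbonyl, giving 2,5-cis tetrahydrofuran diester A5.
- For: two bonds and the ring form in one convergent step, which is stronger than the chosen closure in bonds formed. The 2,5-cis outcome and the trans cyclopropane map correctly onto the target.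
- Against: C3 arrives as a quaternary diester. Turning it into a CH–CH3 trans to the C2 aryl takes decarboxylation, reduction, activation and deoxygenation, through an epimerisable ester. The strongly donating 4-alkoxyaryl group makes cyclopropane opening reversible, which threatens both enantiopurity and the C4/C5 relationship. Enantioenriched A3 is not simple to obtain.
- Comparison: the chosen strategy offers every carbon already at its final oxidation level and nothing to edit after ring closure.

**Alternative 3:** C4–C5 is disconnected. In the forward step, α-aryl-α-alkoxyacetic acid A6, tethered through O1 to the C2–C3 homoallyl unit, is decarboxylated; the C5 radical adds 5-exo to the vinyl group and hydrogen-atom transfer makes the C4 methyl, giving protected target A7.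
- For: the protected target is reached directly, and two stereocentres (C4 and C5) are set in the closure against one in the chosen route. On that count it is stronger, and the chair-like transition state for hexenyl radical closure predicts the required 3,4-trans and 4,5-cis pattern.
- Against: the radical is both benzylic and α-alkoxy, so it adds slowly and reversibly to an unactivated alkene, while reduction and oxidation to the oxocarbenium ion compete. Two centres rest on small energy differences. The O1 ether between two secondary benzylic carbons must be built by a hindered etherification. The benzyl and SEM groups bring the same deprotection problems as in Alternative 1.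
- Comparison: the chosen strategy leaves only one centre to a fast polar closure, and that centre is backed by the thermodynamic preference.

Key step: step 17

## Route

TBS = tert-butyldimethylsilyl. Remark on the chemistry: the arylmagnesium bromide 14 is assumed to keep its titre as a THF solution under argon, so that one batch serves both aryl additions (steps 9 and 14).

Step 1
Reactants: 1 (E)-pent-3-en-2-ol (racemic); 2 vinyl propanoate
Product: 3 (R,E)-pent-3-en-2-yl propanoate
Conditions: Novozym 435 (immobilised Candida antarctica lipase B), 2 (0.6 equiv), hexane, rt, stopped just short of 50% conversion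
Reagents that add atoms: none
Why: Lipase-catalysed kinetic resolution by irreversible transesterification; this lipase acylates the (R)-enantiomer of secondary alcohols with one small (methyl) and one larger (propenyl) group, so the ester should be (R) and the (S)-alcohol is left behind. The acyl donor installs the propanoate needed for the next step.

Step 2
Reactants: 3 (R,E)-pent-3-en-2-yl propanoate
Product: 6 (2R,3S,E)-2,3-dimethylhex-4-enoic acid, via (Z)-silyl ketene acetal 4 (not isolated), via silyl ester 5 (not isolated)
Conditions: LiN(iPr)2, THF/DMPU, −78 °C; TBSCl; −78 to 60 °C; then aq. HCl, THF, rt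
Reagents that add atoms: none
Why: Ireland–Claisen rearrangement: enolisation in the presence of DMPU should give mainly the (Z)-silyl ketene acetal 4 (methyl cis to OSi). Its [3,3] shift through a chair with the carbinol methyl equatorial forms the future C3–C4 bond, transfers the C–O chirality and places the two methyls syn, i.e. (2R,3S) with an E alkene; silyl ester 5 is hydrolysed on work-up.

Step 3
Reactants: 6 (2R,3S,E)-2,3-dimethylhex-4-enoic acid
Product: 7 (2R,3S,E)-2,3-dimethylhex-4-en-1-ol
Conditions: LiAlH4, Et2O, 0 °C to rt
Reagents that add atoms: none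
Why: Hydride reduction of a carboxylic acid; the α-centre sits in a carboxylate during the reaction and is not epimerised.

Step 4
Reactants: 7 (2R,3S,E)-2,3-dimethylhex-4-en-1-ol
Product: 8 (2E,4S,5R)-6-iodo-4,5-dimethylhex-2-ene
Conditions: I2, PPh3, imidazole, CH2Cl2, 0 °C to rt
Reagents that add atoms: iodine, II
Why: Appel-type iodination of a primary alcohol through the alkoxyphosphonium ion and SN2 attack by iodide; no stereocentre is involved.

Step 5
Reactants: 9 ethyl (S)-lactate; 10 4-bromo-2-methoxyphenol
Product: 11 ethyl (R)-2-(4-bromo-2-methoxyphenoxy)propanoate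
Conditions: PPh3, DIAD, THF, 0 °C to rt
Reagents that add atoms: none
Why: Mitsunobu etherification; the phenol displaces the activated lactate hydroxyl by SN2 with inversion, (S) to (R), which fixes C8''.

Step 6
Reactants: 11 ethyl (R)-2-(4-bromo-2-methoxyphenoxy)propanoate
Product: 12 (R)-2-(4-bromo-2-methoxyphenoxy)-N-methoxy-N-methylpropanamide
Conditions: MeNH(OMe)·HCl, iPrMgCl, THF, −20 °C
Reagents that add atoms: N,O-dimethylhydroxylamine hydrochloride, CNOC.Cl
Why: Weinreb amide formation by aminolysis of the ester with the magnesium amide; at this temperature the weakly basic amide should not enolise the α-aryloxy centre, and the aryl bromide does not exchange with iPrMgCl.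

Step 7
Reactants: 10 4-bromo-2-methoxyphenol
Product: 13 (4-bromo-2-methoxyphenoxy)(tert-butyl)dimethylsilane
Conditions: TBSCl, imidazole, DMF, rt
Reagents that add atoms: tert-butyldimethylsilyl chloride, CC(C)(C)[Si](C)(C)Cl
Why: Standard silylation of a phenol; the aryl silyl ether tolerates magnesium insertion and serves as the precursor of both ring A and ring C.

Step 8
Reactants: 13 (4-bromo-2-methoxyphenoxy)(tert-butyl)dimethylsilane
Product: 14 [4-(TBS-oxy)-3-methoxyphenyl]magnesium bromide, obtained as a titrated THF solution
Conditions: Mg turnings, THF, rt to reflux; solution titrated and stored under argon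
Reagents that add atoms: magnesium, [Mg]
Why: Grignard formation by insertion of magnesium into the aryl C–Br bond; the aryl silyl ether and the methoxy group are inert to the reagent. One batch is made and drawn on twice, for the ketone synthesis (step 9) and for the aldehyde addition (step 14).

Step 9
Reactants: 14 [4-(TBS-oxy)-3-methoxyphenyl]magnesium bromide; 12 (R)-2-(4-bromo-2-methoxyphenoxy)-N-methoxy-N-methylpropanamide
Product: 15 (R)-2-(4-bromo-2-methoxyphenoxy)-1-[4-(TBS-oxy)-3-methoxyphenyl]propan-1-one
Conditions: 14 (1.2 equiv, THF solution), 12, THF, 0 °C; aq. NH4Cl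
Reagents that add atoms: none
Why: Weinreb ketone synthesis: the aryl Grignard reagent adds once and the chelated tetrahedral intermediate releases the ketone only on work-up, so the α-centre is not exposed to base as a ketone. The aryl bromide of 12 does not exchange with an arylmagnesium halide at this temperature.

Step 10
Reactants: 15 (R)-2-(4-bromo-2-methoxyphenoxy)-1-[4-(TBS-oxy)-3-methoxyphenyl]propan-1-one
Product: 16 (1R,2R)-2-(4-bromo-2-methoxyphenoxy)-1-[4-(TBS-oxy)-3-methoxyphenyl]propan-1-ol
Conditions: (R)-2-methyl-CBS-oxazaborolidine (0.2 equiv), BH3·SMe2, THF, −20 °C; MeOH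
Reagents that add atoms: none
Why: Corey–Bakshi–Shibata reduction: with the aryl group as the large substituent the (R)-catalyst delivers hydride to the face that gives the (1R) carbinol. Felkin–Anh attack anti to the C8''–OAr bond prefers the same face, so catalyst and substrate are matched and the threo alcohol should dominate; borane does not enolise the ketone.

Step 11
Reactants: 16 (1R,2R)-2-(4-bromo-2-methoxyphenoxy)-1-[4-(TBS-oxy)-3-methoxyphenyl]propan-1-ol
Product: 17 (1R,2R)-2-(4-bromo-2-methoxyphenoxy)-1-(TBS-oxy)-1-[4-(TBS-oxy)-3-methoxyphenyl]propane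
Conditions: TBSOTf, 2,6-lutidine, CH2Cl2, 0 °C
Reagents that add atoms: tert-butyldimethylsilyl triflate, CC(C)(C)[Si](C)(C)OS(=O)(=O)C(F)(F)F
Why: Silylation of a hindered secondary alcohol with the silyl triflate; the alkyl silyl ether withstands organozinc, organomagnesium, carbonate base and the quinone oxidant, and keeps C7''–O distinct from the later C5–OH.

Step 12
Reactants: 8 (2E,4S,5R)-6-iodo-4,5-dimethylhex-2-ene; 17 (1R,2R)-2-(4-bromo-2-methoxyphenoxy)-1-(TBS-oxy)-1-[4-(TBS-oxy)-3-methoxyphenyl]propane
Product: 19 (1R,2R)-2-{4-[(2S,3R,4E)-2,3-dimethylhex-4-en-1-yl]-2-methoxyphenoxy}-1-(TBS-oxy)-1-[4-(TBS-oxy)-3-methoxyphenyl]propane, via alkylzinc iodide 18 (not isolated)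
Conditions: 8, Zn dust, LiCl, THF, 40 °C; then 17, Pd(OAc)2 (2 mol%), SPhos (4 mol%), THF, rt to 50 °C
Reagents that add atoms: none
Why: Negishi sp3–sp2 coupling: zinc inserts into the primary C–I bond, the alkylzinc iodide transmetalates to the arylpalladium bromide, and the bulky biarylphosphine favours reductive elimination over β-hydride elimination. Silyl ethers and the alkene are inert; the descriptors of the chain change only because the CIP ranks change.

Step 13
Reactants: 19 (1R,2R)-2-{4-[(2S,3R,4E)-2,3-dimethylhex-4-en-1-yl]-2-methoxyphenoxy}-1-(TBS-oxy)-1-[4-(TBS-oxy)-3-methoxyphenyl]propane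
Product: 21 (2R,3S)-4-{4-[(1R,2R)-1-(TBS-oxy)-1-[4-(TBS-oxy)-3-methoxyphenyl]propan-2-yl]oxy-3-methoxyphenyl}-2,3-dimethylbutanal, via vicinal diol 20 (not isolated)
Conditions: OsO4 (2 mol%), NaIO4, 2,6-lutidine, dioxane/H2O (3:1), rt
Reagents that add atoms: osmium tetroxide, O=[Os](=O)(=O)=O (carries the oxygen to the alkene); sodium periodate, [Na+].[O-]I(=O)(=O)=O (terminal oxidant that restores it)
Why: Lemieux–Johnson oxidation: catalytic dihydroxylation of the only alkene and periodate cleavage of diol 20 in the same flask. The buffered conditions spare the electron-rich arenes and the α-methyl centre of the aldehyde, which is used at once.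

Step 14
Reactants: 21 (2R,3S)-4-{4-[(1R,2R)-1-(TBS-oxy)-1-[4-(TBS-oxy)-3-methoxyphenyl]propan-2-yl]oxy-3-methoxyphenyl}-2,3-dimethylbutanal; 14 [4-(TBS-oxy)-3-methoxyphenyl]magnesium bromide
Product: 22 (1S,2R,3S)-1-[4-(TBS-oxy)-3-methoxyphenyl]-4-{4-[(1R,2R)-1-(TBS-oxy)-1-[4-(TBS-oxy)-3-methoxyphenyl]propan-2-yl]oxy-3-methoxyphenyl}-2,3-dimethylbutan-1-ol
Conditions: 14 (1.5 equiv, THF solution), THF, −78 °C; aq. NH4Cl
Reagents that add atoms: none
Why: Grignard addition to an α-chiral aldehyde; Felkin–Anh approach anti to the C3 chain and past hydrogen should favour the (1S) carbinol (OH syn to the C4 methyl), the relationship that becomes C4/C5 cis in the ring. The minor epimer is removed by chromatography.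

Step 15
Reactants: 22 (1S,2R,3S)-1-[4-(TBS-oxy)-3-methoxyphenyl]-4-{4-[(1R,2R)-1-(TBS-oxy)-1-[4-(TBS-oxy)-3-methoxyphenyl]propan-2-yl]oxy-3-methoxyphenyl}-2,3-dimethylbutan-1-ol
Product: 23 (1S,2R,3S)-1-(4-hydroxy-3-methoxyphenyl)-4-{4-[(1R,2R)-1-(4-hydroxy-3-methoxyphenyl)-1-(TBS-oxy)propan-2-yl]oxy-3-methoxyphenyl}-2,3-dimethylbutan-1-ol
Conditions: Cs2CO3, DMF/H2O (10:1), rt
Reagents that add atoms: none
Why: Selective cleavage of aryl silyl ethers by mild base: phenoxide is a good leaving group from silicon, whereas the secondary alkyl silyl ether at C7'' is inert under these conditions.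

Step 16
Reactants: 23 (1S,2R,3S)-1-(4-hydroxy-3-methoxyphenyl)-4-{4-[(1R,2R)-1-(4-hydroxy-3-methoxyphenyl)-1-(TBS-oxy)propan-2-yl]oxy-3-methoxyphenyl}-2,3-dimethylbutan-1-ol
Product: 24 (1S,2R,3S)-1-(4-acetoxy-3-methoxyphenyl)-4-{4-[(1R,2R)-1-(4-acetoxy-3-methoxyphenyl)-1-(TBS-oxy)propan-2-yl]oxy-3-methoxyphenyl}-2,3-dimethylbutan-1-ol
Conditions: Ac2O, 1 M aq. NaOH, THF, 0 °C
Reagents that add atoms: acetic anhydride, CC(=O)OC(C)=O
Why: Schotten–Baumann-type acetylation: phenoxides are acylated far faster than a neutral secondary alcohol in aqueous base, so both phenols become acetates and C5–OH stays free. The acetates raise the oxidation potential of rings A and C for the next step.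

Step 17
Reactants: 24 (1S,2R,3S)-1-(4-acetoxy-3-methoxyphenyl)-4-{4-[(1R,2R)-1-(4-acetoxy-3-methoxyphenyl)-1-(TBS-oxy)propan-2-yl]oxy-3-methoxyphenyl}-2,3-dimethylbutan-1-ol
Product: 26 (2R,3R,4R,5S)-5-(4-acetoxy-3-methoxyphenyl)-2-{4-[(1R,2R)-1-(4-acetoxy-3-methoxyphenyl)-1-(TBS-oxy)propan-2-yl]oxy-3-methoxyphenyl}-3,4-dimethyltetrahydrofuran, via benzylic cation 25 (not isolated)
Conditions: DDQ (1.05 equiv), 4 Å molecular sieves, CH2Cl2, −20 to 0 °C
Reagents that add atoms: none
Why: DDQ forms a charge-transfer complex with ring B, the only dialkoxyarene in 24, and removes hydride from C2–H (or an electron, a proton and a second electron), giving benzylic cation 25, which the para ether oxygen stabilises as a quinone-methide-like oxocarbenium ion. The C5 hydroxyl adds to C2 in a 5-exo-trig closure (the cationic C2–aryl unit lies outside the forming ring) to form O1–C2, and the proton passes to the reduced quinone. The closest known reaction type is the quinone-mediated or anodic dehydrogenative etherification and lactonisation of electron-rich alkylarenes that carry a tethered oxygen nucleophile. C2 is the only new stereocentre and is controlled by the C3 methyl: in the envelope transition state the planar aryl cation avoids allylic strain with that methyl, so O1 adds to the face that leaves the aryl trans to it (2R), which is also the more stable arrangement should the ether ionise again. Site selectivity is needed against C5–H and C7''–H, both benzylic and oxygenated, and is secured by the acetates, which make rings A and C poor donors and their benzylic cations poorly stabilised. Selectivity against the C2–H of product 26 is not secured by the substrate and rests on using close to one equivalent of oxidant at low temperature under dry conditions. The C7'' silyl ether keeps that oxygen from adding to the ipso carbon of ring B in 25.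

Step 18
Reactants: 26 (2R,3R,4R,5S)-5-(4-acetoxy-3-methoxyphenyl)-2-{4-[(1R,2R)-1-(4-acetoxy-3-methoxyphenyl)-1-(TBS-oxy)propan-2-yl]oxy-3-methoxyphenyl}-3,4-dimethyltetrahydrofuran
Product: 27 (2R,3R,4R,5S)-5-(4-hydroxy-3-methoxyphenyl)-2-{4-[(1R,2R)-1-(4-hydroxy-3-methoxyphenyl)-1-(TBS-oxy)propan-2-yl]oxy-3-methoxyphenyl}-3,4-dimethyltetrahydrofuran
Conditions: K2CO3, MeOH, rt
Reagents that add atoms: none
Why: Methanolysis of the two aryl acetates under mild base; the alkyl silyl ether and the benzylic ether centres are stable at room temperature under these conditions.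

Step 19
Reactants: 27 (2R,3R,4R,5S)-5-(4-hydroxy-3-methoxyphenyl)-2-{4-[(1R,2R)-1-(4-hydroxy-3-methoxyphenyl)-1-(TBS-oxy)propan-2-yl]oxy-3-methoxyphenyl}-3,4-dimethyltetrahydrofuran
Product: 28 the target, (1R,2R)-1-(4-hydroxy-3-methoxyphenyl)-2-{4-[(2R,3R,4R,5S)-5-(4-hydroxy-3-methoxyphenyl)-3,4-dimethyltetrahydrofuran-2-yl]-2-methoxyphenoxy}propan-1-ol
Conditions: TBAF, THF, 0 °C to rt
Reagents that add atoms: none
Why: Fluoride-mediated cleavage of the remaining Si–O bond; the non-acidic conditions avoid ionisation at C2, C5 and C7''.

## Compound list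

1 | (E)-pent-3-en-2-ol (racemic) | C/C=C/C(C)O | starting material
2 | vinyl propanoate | CCC(=O)OC=C | starting material
3 | (R,E)-pent-3-en-2-yl propanoate | CCC(=O)O[C@H](C)/C=C/C | intermediate
4 | (Z)-O-TBS ketene acetal of 3 (methyl cis to OSi) | C/C=C(\O[Si](C)(C)C(C)(C)C)O[C@H](C)/C=C/C | intermediate (not isolated)
5 | tert-butyldimethylsilyl (2R,3S,E)-2,3-dimethylhex-4-enoate | C/C=C/[C@H](C)[C@@H](C)C(=O)O[Si](C)(C)C(C)(C)C | intermediate (not isolated)
6 | (2R,3S,E)-2,3-dimethylhex-4-enoic acid | C/C=C/[C@H](C)[C@@H](C)C(=O)O | intermediate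
7 | (2R,3S,E)-2,3-dimethylhex-4-en-1-ol | C/C=C/[C@H](C)[C@@H](C)CO | intermediate
8 | (2E,4S,5R)-6-iodo-4,5-dimethylhex-2-ene | C/C=C/[C@H](C)[C@@H](C)CI | intermediate
9 | ethyl (S)-lactate | C[C@H](O)C(=O)OCC | starting material
10 | 4-bromo-2-methoxyphenol | COc1cc(Br)ccc1O | starting material
11 | ethyl (R)-2-(4-bromo-2-methoxyphenoxy)propanoate | C[C@@H](Oc1ccc(Br)cc1OC)C(=O)OCC | intermediate
12 | (R)-2-(4-bromo-2-methoxyphenoxy)-N-methoxy-N-methylpropanamide | C[C@@H](Oc1ccc(Br)cc1OC)C(=O)N(C)OC | intermediate
13 | (4-bromo-2-methoxyphenoxy)(tert-butyl)dimethylsilane | COc1cc(Br)ccc1O[Si](C)(C)C(C)(C)C | intermediate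
14 | [4-(TBS-oxy)-3-methoxyphenyl]magnesium bromide (titrated THF solution) | COc1cc([Mg]Br)ccc1O[Si](C)(C)C(C)(C)C | intermediate
15 | (R)-2-(4-bromo-2-methoxyphenoxy)-1-[4-(TBS-oxy)-3-methoxyphenyl]propan-1-one | C[C@@H](Oc1ccc(Br)cc1OC)C(=O)c1ccc(O[Si](C)(C)C(C)(C)C)c(OC)c1 | intermediate
16 | (1R,2R)-2-(4-bromo-2-methoxyphenoxy)-1-[4-(TBS-oxy)-3-methoxyphenyl]propan-1-ol | COc1cc([C@@H](O)[C@@H](C)Oc2ccc(Br)cc2OC)ccc1O[Si](C)(C)C(C)(C)C | intermediate
17 | (1R,2R)-2-(4-bromo-2-methoxyphenoxy)-1-(TBS-oxy)-1-[4-(TBS-oxy)-3-methoxyphenyl]propane | COc1cc([C@@H](O[Si](C)(C)C(C)(C)C)[C@@H](C)Oc2ccc(Br)cc2OC)ccc1O[Si](C)(C)C(C)(C)C | intermediate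
18 | [(2R,3S,E)-2,3-dimethylhex-4-en-1-yl]zinc iodide | C/C=C/[C@H](C)[C@@H](C)C[Zn]I | intermediate (not isolated)
19 | (1R,2R)-2-{4-[(2S,3R,4E)-2,3-dimethylhex-4-en-1-yl]-2-methoxyphenoxy}-1-(TBS-oxy)-1-[4-(TBS-oxy)-3-methoxyphenyl]propane | COc1cc([C@@H](O[Si](C)(C)C(C)(C)C)[C@@H](C)Oc2ccc(C[C@H](C)[C@@H](C)/C=C/C)cc2OC)ccc1O[Si](C)(C)C(C)(C)C | intermediate
20 | 4,5-diol of 19 (both syn-addition diastereomers) | COc1cc([C@@H](O[Si](C)(C)C(C)(C)C)[C@@H](C)Oc2ccc(C[C@H](C)[C@@H](C)C(O)C(C)O)cc2OC)ccc1O[Si](C)(C)C(C)(C)C | intermediate (not isolated)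
21 | (2R,3S)-4-{4-[(1R,2R)-1-(TBS-oxy)-1-[4-(TBS-oxy)-3-methoxyphenyl]propan-2-yl]oxy-3-methoxyphenyl}-2,3-dimethylbutanal | COc1cc([C@@H](O[Si](C)(C)C(C)(C)C)[C@@H](C)Oc2ccc(C[C@H](C)[C@@H](C)C=O)cc2OC)ccc1O[Si](C)(C)C(C)(C)C | intermediate
22 | (1S,2R,3S)-1-[4-(TBS-oxy)-3-methoxyphenyl]-4-{4-[(1R,2R)-1-(TBS-oxy)-1-[4-(TBS-oxy)-3-methoxyphenyl]propan-2-yl]oxy-3-methoxyphenyl}-2,3-dimethylbutan-1-ol (three silyl ethers) | COc1cc([C@@H](O[Si](C)(C)C(C)(C)C)[C@@H](C)Oc2ccc(C[C@H](C)[C@@H](C)[C@H](O)c3ccc(O[Si](C)(C)C(C)(C)C)c(OC)c3)cc2OC)ccc1O[Si](C)(C)C(C)(C)C | intermediate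
23 | bisphenol of 22 (C7'' silyl ether kept) | COc1cc([C@@H](O[Si](C)(C)C(C)(C)C)[C@@H](C)Oc2ccc(C[C@H](C)[C@@H](C)[C@H](O)c3ccc(O)c(OC)c3)cc2OC)ccc1O | intermediate
24 | key-step precursor: diacetate of 23 with free C5–OH | COc1cc([C@@H](O[Si](C)(C)C(C)(C)C)[C@@H](C)Oc2ccc(C[C@H](C)[C@@H](C)[C@H](O)c3ccc(OC(C)=O)c(OC)c3)cc2OC)ccc1OC(C)=O | intermediate
25 | C2 benzylic cation of 24 | COc1cc([C@@H](O[Si](C)(C)C(C)(C)C)[C@@H](C)Oc2ccc([CH+][C@H](C)[C@@H](C)[C@H](O)c3ccc(OC(C)=O)c(OC)c3)cc2OC)ccc1OC(C)=O | intermediate (not isolated)
26 | key-step product: (2R,3R,4R,5S)-tetrahydrofuran, two aryl acetates, C7'' silyl ether | COc1cc([C@@H](O[Si](C)(C)C(C)(C)C)[C@@H](C)Oc2ccc([C@@H]3O[C@H](c4ccc(OC(C)=O)c(OC)c4)[C@H](C)[C@H]3C)cc2OC)ccc1OC(C)=O | intermediate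
27 | bisphenol of 26 (C7'' silyl ether kept) | COc1cc([C@@H](O[Si](C)(C)C(C)(C)C)[C@@H](C)Oc2ccc([C@@H]3O[C@H](c4ccc(O)c(OC)c4)[C@H](C)[C@H]3C)cc2OC)ccc1O | intermediate
28 | CNP0171079.2 | COc1cc([C@@H](O)[C@@H](C)Oc2ccc([C@@H]3O[C@H](c4ccc(O)c(OC)c4)[C@H](C)[C@H]3C)cc2OC)ccc1O | target

## Step count and risk

Total step count: 19. Longest linear sequence: 13 steps (from 9 through steps 5, 6 and 9 to 19; the line from 10 through steps 7, 8 and 9 to 19 is equally long).

**Step 17 (key step).** The most likely failure is a second hydride abstraction from C2–H of the product: the cyclic dialkoxybenzyl ether is at least as good a hydride donor as the methylene it came from, so material may be lost to the oxocarbenium ion and, after work-up, to a ring-opened ketone. Incomplete site selectivity is the lesser concern. Fallback: cyclodehydration of a 1,4-diol, which reaches the same cation without an oxidant; it sets out from alcohol 7 and bromide 17 and returns at 26. Alcohol 7 is oxidised with Dess–Martin periodinane to (2R,3S,E)-2,3-dimethylhex-4-enal F1. Bromide 17 is lithiated (n-BuLi, THF, −78 °C) and added to F1, giving the C2 carbinol F2 as a mixture of C2 epimers, both of which serve. OsO4/NaIO4 cleaves the alkene and the hydroxy aldehyde closes to the lactol F3. Excess Grignard reagent 14 opens it to the 1,4-diol F4, with C5 set as in step 14. Cs2CO3 in DMF/H2O frees the two phenols to give the bisphenol diol F5, and Ac2O in aqueous NaOH acetylates them to give the diol diacetate F6. BF3·OEt2 in CH2Cl2 at −78 °C ionises only the C2 carbinol on ring B, and the C5 hydroxyl closes the ring through cation 25 to give 26.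

**Step 2.** The likely failure is incomplete geometric control in the enolisation, which carries the anti-dimethyl diastereomer forward. Fallback: an enol ether Claisen rearrangement in which the geometry is set by catalysis; it sets out from ester 3 and returns at alcohol 7. K2CO3 in MeOH releases (R,E)-pent-3-en-2-ol F7, and NaH with allyl bromide gives the allyl ether F8. [IrCl(C8H14)2]2, PCy3 and NaBPh4 isomerise the terminal allyl group to the (E)-propenyl ether F9. Heating then gives aldehyde F1 through a chair with all three methyl groups equatorial, and NaBH4 reduces F1 to 7.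

**Step 14.** The likely failure is poor facial selectivity, since the Felkin–Anh bias of an α-methyl aldehyde toward an aryl Grignard reagent is modest; α-epimerisation of 21 is a second concern. Fallback: set C5 by reagent control; it sets out from 22 as its C5 epimer mixture and returns at 22. Dess–Martin oxidation gives the aryl ketone F10. Reduction with the appropriate 2-methyl-CBS-oxazaborolidine enantiomer and BH3·SMe2, with ring C as the large group, should return the (1S) carbinol 22. Here the catalyst has to override the substrate preference.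

**Step 10.** The likely failure is insufficient facial selectivity if the branched, oxygenated α-substituent competes with the aryl group for the large-group role, or if borane is held by the ether oxygens. Fallback: make the erythro alcohol on purpose and invert it; it sets out from ketone 15 and returns at 16. Zn(BH4)2 in Et2O reduces 15 under chelation control to the erythro (1S,2R) alcohol F11. A Mitsunobu reaction with benzoic acid (PPh3, DIAD) inverts C7'' and gives the (1R,2R) benzoate F12. DIBAL-H in CH2Cl2 at −78 °C then removes the benzoate reductively, without freeing the phenol, and returns 16.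

## Further compounds

F1 | step 17 | (2R,3S,E)-2,3-dimethylhex-4-enal | C/C=C/[C@H](C)[C@@H](C)C=O
F2 | step 17 | C2 carbinol from the aryllithium of 17 and F1 (C2 epimers) | COc1cc([C@@H](O[Si](C)(C)C(C)(C)C)[C@@H](C)Oc2ccc(C(O)[C@H](C)[C@@H](C)/C=C/C)cc2OC)ccc1O[Si](C)(C)C(C)(C)C
F3 | step 17 | 5-aryl-3,4-dimethyltetrahydrofuran-2-ol lactol (aryl = ring B with the bis-silylated side chain) | COc1cc([C@@H](O[Si](C)(C)C(C)(C)C)[C@@H](C)Oc2ccc(C3OC(O)[C@H](C)[C@H]3C)cc2OC)ccc1O[Si](C)(C)C(C)(C)C
F4 | step 17 | 1,4-diaryl-2,3-dimethylbutane-1,4-diol with three silyl ethers | COc1cc([C@@H](O[Si](C)(C)C(C)(C)C)[C@@H](C)Oc2ccc(C(O)[C@H](C)[C@@H](C)[C@H](O)c3ccc(O[Si](C)(C)C(C)(C)C)c(OC)c3)cc2OC)ccc1O[Si](C)(C)C(C)(C)C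
F5 | step 17 | bisphenol of F4 (C7'' silyl ether kept) | COc1cc([C@@H](O[Si](C)(C)C(C)(C)C)[C@@H](C)Oc2ccc(C(O)[C@H](C)[C@@H](C)[C@H](O)c3ccc(O)c(OC)c3)cc2OC)ccc1O
F6 | step 17 | diacetate of F5 with both carbinols free | COc1cc([C@@H](O[Si](C)(C)C(C)(C)C)[C@@H](C)Oc2ccc(C(O)[C@H](C)[C@@H](C)[C@H](O)c3ccc(OC(C)=O)c(OC)c3)cc2OC)ccc1OC(C)=O
F7 | step 2 | (R,E)-pent-3-en-2-ol | C/C=C/[C@@H](C)O
F8 | step 2 | (2E,4R)-4-(prop-2-en-1-yloxy)pent-2-ene | C/C=C/[C@@H](C)OCC=C
F9 | step 2 | (2E,4R)-4-[(E)-prop-1-en-1-yloxy]pent-2-ene | C/C=C/[C@@H](C)O/C=C/C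
F10 | step 14 | C5 aryl ketone from 22 | COc1cc([C@@H](O[Si](C)(C)C(C)(C)C)[C@@H](C)Oc2ccc(C[C@H](C)[C@@H](C)C(=O)c3ccc(O[Si](C)(C)C(C)(C)C)c(OC)c3)cc2OC)ccc1O[Si](C)(C)C(C)(C)C
F11 | step 10 | (1S,2R)-2-(4-bromo-2-methoxyphenoxy)-1-[4-(TBS-oxy)-3-methoxyphenyl]propan-1-ol | COc1cc([C@H](O)[C@@H](C)Oc2ccc(Br)cc2OC)ccc1O[Si](C)(C)C(C)(C)C
F12 | step 10 | (1R,2R)-2-(4-bromo-2-methoxyphenoxy)-1-[4-(TBS-oxy)-3-methoxyphenyl]propyl benzoate | COc1cc([C@@H](OC(=O)c3ccccc3)[C@@H](C)Oc2ccc(Br)cc2OC)ccc1O[Si](C)(C)C(C)(C)C
A1 | alternative 1 | C2-aryl butenolide with the protected side chain | COc1cc([C@@H](OCOCC[Si](C)(C)C)[C@@H](C)Oc2ccc([C@@H]3OC(=O)C=C3)cc2OC)ccc1OCc1ccccc1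
A2 | alternative 1 | all-trans 5-aryl-3,4-dimethyl-γ-butyrolactone with the protected side chain | COc1cc([C@@H](OCOCC[Si](C)(C)C)[C@@H](C)Oc2ccc([C@@H]3OC(=O)[C@H](C)[C@H]3C)cc2OC)ccc1OCc1ccccc1
A3 | alternative 2 | dimethyl trans-2-(4-benzyloxy-3-methoxyphenyl)-3-methylcyclopropane-1,1-dicarboxylate | COC(=O)C1(C(=O)OC)[C@@H](c2ccc(OCc3ccccc3)c(OC)c2)[C@@H]1C
A4 | alternative 2 | 3-methoxy-4-(protected side-chain-oxy)benzaldehyde | COc1cc([C@@H](OCOCC[Si](C)(C)C)[C@@H](C)Oc2ccc(C=O)cc2OC)ccc1OCc1ccccc1
A5 | alternative 2 | 2,5-cis-diaryl-4-methyltetrahydrofuran-3,3-dicarboxylate with the protected side chain | COc1cc([C@@H](OCOCC[Si](C)(C)C)[C@@H](C)Oc2ccc([C@@H]3O[C@H](c4ccc(OCc5ccccc5)c(OC)c4)[C@H](C)C3(C(=O)OC)C(=O)OC)cc2OC)ccc1OCc1ccccc1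
A6 | alternative 3 | α-aryl-α-alkoxyacetic acid tethered through O1 to the C2–C3 homoallyl unit (C5 epimers) | COc1cc([C@@H](OCOCC[Si](C)(C)C)[C@@H](C)Oc2ccc([C@H](OC(C(=O)O)c4ccc(OCc5ccccc5)c(OC)c4)[C@H](C)C=C)cc2OC)ccc1OCc1ccccc1
A7 | alternative 3 | target as C7'' SEM ether and bis(benzyl) ether | COc1cc([C@@H](OCOCC[Si](C)(C)C)[C@@H](C)Oc2ccc([C@@H]3O[C@H](c4ccc(OCc5ccccc5)c(OC)c4)[C@H](C)[C@H]3C)cc2OC)ccc1OCc1ccccc1
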